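**Strategy.** Ring C is disconnected at C3–C4. Read backwards, C4 (ketone on ring A), C3 (CH2) and C2 (H-bearing stereocentre between O1 and ring B) are the adduct of an aldehyde C–H bond across a 1,1-disubstituted aryl enol ether. The key step is therefore an enantioselective rhodium-catalysed intramolecular hydroacylation: the formyl group on ring A adds across the O1–C2(=C3H2)–aryl unit of the achiral aldehyde 10, closing ring C and setting C2 in one operation, with no base-labile chalcone intermediate. Aldehyde 10 is assembled from an ortho-prenylated, ortho-formylated 3,5-dimethoxyphenol and an isovanillin-derived chlorohydrin by Mitsunobu etherification and dehydrochlorination. Chelation-controlled 5-O-demethylation and MOM removal finish the route.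

Key step: step 7

Assumption: flavanone numbering is used (O1, C2, C3, C4 in ring C; ring A is the benzo ring, ring B the 2-aryl group); the target is the (2S) enantiomer. The sense of induction in step 7 cannot be assigned in advance: the ligand antipode that furnishes (2S)-11 in a pilot run is the one to be used.

Step 1
Reactants: 1 3,5-dimethoxyphenol; 2 prenyl bromide (1-bromo-3-methylbut-2-ene)
Product: 3 3,5-dimethoxy-2-(3-methylbut-2-en-1-yl)phenol
Conditions: NaH, toluene, 0 °C to rt
Reagents that add atoms: none
Why: Ortho C-alkylation of a sodium phenoxide in a non-coordinating solvent (phenolate C-prenylation): the tight ion pair should deliver the allylic bromide to the ortho carbon, the two ortho positions of 1 are equivalent, and the dienone tautomerises to 3.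

Step 2
Reactants: 3 3,5-dimethoxy-2-(3-methylbut-2-en-1-yl)phenol
Product: 5 2-hydroxy-4,6-dimethoxy-3-(3-methylbut-2-en-1-yl)benzaldehyde, via ortho-hydroxymethyl phenol 4 (not isolated)
Conditions: MgCl2, Et3N, paraformaldehyde, MeCN, reflux
Reagents that add atoms: paraformaldehyde (formaldehyde), C=O
Why: Casnati–Skattebøl ortho-formylation: the magnesium phenoxide should hydroxymethylate the only free ortho position, and a second formaldehyde oxidises the benzylic alkoxide 4 by hydride transfer, so the position between the two methoxy groups is not touched.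

Step 3
Reactants: 6 isovanillin (3-hydroxy-4-methoxybenzaldehyde)
Product: 7 4-methoxy-3-(methoxymethoxy)benzaldehyde
Conditions: MOMCl, iPr2NEt, CH2Cl2, 0 °C to rt
Reagents that add atoms: chloromethyl methyl ether, COCCl
Why: O-alkylation of the phenol with a reactive alpha-chloro ether (MOM protection), which masks the ring B hydroxyl through the Mitsunobu, base and rhodium steps.

Step 4
Reactants: 7 4-methoxy-3-(methoxymethoxy)benzaldehyde
Product: 8 racemic 2-chloro-1-[4-methoxy-3-(methoxymethoxy)phenyl]ethan-1-ol
Conditions: ICH2Cl, MeLi·LiBr, THF, −78 °C; then AcOH, −78 °C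
Reagents that add atoms: chloroiodomethane, ClCI
Why: Carbenoid addition: iodine–lithium exchange in the presence of the aldehyde gives chloromethyllithium, which adds to the formyl group, and protonation at −78 °C should keep the chlorohydrin from closing to the epoxide; the racemic carbinol centre is destroyed in step 6.

Step 5
Reactants: 5 2-hydroxy-4,6-dimethoxy-3-(3-methylbut-2-en-1-yl)benzaldehyde; 8 racemic 2-chloro-1-[4-methoxy-3-(methoxymethoxy)phenyl]ethan-1-ol
Product: 9 racemic 2-{2-chloro-1-[4-methoxy-3-(methoxymethoxy)phenyl]ethoxy}-4,6-dimethoxy-3-(3-methylbut-2-en-1-yl)benzaldehyde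
Conditions: PPh3, DIAD, THF, 0 °C to rt
Reagents that add atoms: none
Why: Mitsunobu etherification: the hydrogen-bonded salicylaldehyde-type phenol of 5 is acidic enough to protonate the betaine and should displace the benzylic oxyphosphonium of 8; the configuration of the new centre is irrelevant because it becomes sp2 in step 6.

Step 6
Reactants: 9 racemic 2-{2-chloro-1-[4-methoxy-3-(methoxymethoxy)phenyl]ethoxy}-4,6-dimethoxy-3-(3-methylbut-2-en-1-yl)benzaldehyde
Product: 10 4,6-dimethoxy-2-({1-[4-methoxy-3-(methoxymethoxy)phenyl]ethenyl}oxy)-3-(3-methylbut-2-en-1-yl)benzaldehyde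
Conditions: KOtBu, THF, 0 °C to rt; purification on Et3N-deactivated silica
Reagents that add atoms: none
Why: E2 dehydrochlorination of a beta-chloroethyl aryl ether (standard aryl vinyl ether synthesis): the only beta-hydrogen is the benzylic, oxygen-bearing one, so loss of HCl can give only the 1,1-disubstituted enol ether, and the non-enolisable aldehyde should tolerate the hindered base.

Step 7
Reactants: 10 4,6-dimethoxy-2-({1-[4-methoxy-3-(methoxymethoxy)phenyl]ethenyl}oxy)-3-(3-methylbut-2-en-1-yl)benzaldehyde
Product: 11 (2S)-5,7-dimethoxy-2-[4-methoxy-3-(methoxymethoxy)phenyl]-8-(3-methylbut-2-en-1-yl)-2,3-dihydro-4H-chromen-4-one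
Conditions: [Rh(cod)Cl]2 (2.5 mol %), DTBM-SEGPHOS (5 mol %, the antipode that gives 2S), Na[B(3,5-(CF3)2C6H3)4] (5 mol %), anhydrous 1,4-dioxane, 80 °C
Reagents that add atoms: none
Why: Proposed new method: the cationic monovalent rhodium–bisphosphine complex should insert into the formyl C–H bond of 10 to give an acyl trivalent rhodium hydride held near the enol ether by O1, the alkene then inserts into Rh–H with hydride delivered to C2 and rhodium bound to the unhindered terminal carbon C3, and C–C reductive elimination from the seven-membered acyl–alkyl rhodacycle forms the C3–C4 bond in an atom-economic isomerisation. The closest known reaction type is the rhodium-catalysed enantioselective endo-hydroacylation of ortho-(2-substituted allyl)benzaldehydes to 3-substituted tetralones, from which 10 differs in that the benzylic CH2 of the tether is the ether oxygen O1. Ring C closes in a formal 6-endo-trig mode, the acyl carbon bonding to the terminal alkene carbon. The C2 stereocentre is created in the hydride insertion and is controlled by the chiral pocket of DTBM-SEGPHOS, which differentiates the two faces of the 1,1-disubstituted enol ether. The step needs endo over exo regioselectivity (exo closure would give a 2-aryl-2-methylbenzofuran-3-one through a tertiary alkylrhodium) and hydroacylation over decarbonylation; the 1,1-disubstitution and the primary alkylrhodium should secure the first and the two ortho oxygen donors that stabilise the acylrhodium hydride the second, while the enol ether has no allylic hydrogen to isomerise and the prenyl alkene on C8 cannot reach the metal.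

Step 8
Reactants: 11 (2S)-5,7-dimethoxy-2-[4-methoxy-3-(methoxymethoxy)phenyl]-8-(3-methylbut-2-en-1-yl)-2,3-dihydro-4H-chromen-4-one
Product: 12 (2S)-5-hydroxy-7-methoxy-2-[4-methoxy-3-(methoxymethoxy)phenyl]-8-(3-methylbut-2-en-1-yl)-2,3-dihydro-4H-chromen-4-one
Conditions: MgI2·OEt2, THF, 60 °C; 1 M HCl work-up
Reagents that add atoms: none
Why: Chelation-controlled demethylation of an aryl methyl ether peri to a ketone: the magnesium ion binds C4=O and the C5 methoxy oxygen and iodide removes that methyl group by SN2, a transformation known for 5-methoxy-8-prenylflavanones, while the C7 and ring B methoxy groups, the prenyl group and the C2 centre should not be engaged under these base-free conditions.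

Step 9
Reactants: 12 (2S)-5-hydroxy-7-methoxy-2-[4-methoxy-3-(methoxymethoxy)phenyl]-8-(3-methylbut-2-en-1-yl)-2,3-dihydro-4H-chromen-4-one
Product: 13 (2S)-5-hydroxy-2-(3-hydroxy-4-methoxyphenyl)-7-methoxy-8-(3-methylbut-2-en-1-yl)-2,3-dihydro-4H-chromen-4-one
Conditions: 3 M HCl, MeOH, 40 °C
Reagents that add atoms: none
Why: Acid-catalysed acetal cleavage (MOM deprotection) in methanol, which traps the methoxymethyl cation as dimethoxymethane; the C2 centre should hold because flavanones racemise by base-mediated ring opening, and no free hydroxyl is ortho to the prenyl group, so chroman formation is excluded.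

**Compound list**

1 | 3,5-dimethoxyphenol | COc1cc(O)cc(OC)c1 | starting material
2 | prenyl bromide (1-bromo-3-methylbut-2-ene) | CC(C)=CCBr | starting material
3 | 3,5-dimethoxy-2-(3-methylbut-2-en-1-yl)phenol | COc1cc(O)c(CC=C(C)C)c(OC)c1 | intermediate
4 | 2-(hydroxymethyl)-3,5-dimethoxy-6-(3-methylbut-2-en-1-yl)phenol (formed as its magnesium salt) | COc1cc(OC)c(CO)c(O)c1CC=C(C)C | intermediate (not isolated)
5 | 2-hydroxy-4,6-dimethoxy-3-(3-methylbut-2-en-1-yl)benzaldehyde | COc1cc(OC)c(C=O)c(O)c1CC=C(C)C | intermediate
6 | isovanillin (3-hydroxy-4-methoxybenzaldehyde) | COc1ccc(C=O)cc1O | starting material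
7 | 4-methoxy-3-(methoxymethoxy)benzaldehyde | COCOc1cc(C=O)ccc1OC | intermediate
8 | racemic 2-chloro-1-[4-methoxy-3-(methoxymethoxy)phenyl]ethan-1-ol | COCOc1cc(C(O)CCl)ccc1OC | intermediate
9 | racemic 2-{2-chloro-1-[4-methoxy-3-(methoxymethoxy)phenyl]ethoxy}-4,6-dimethoxy-3-(3-methylbut-2-en-1-yl)benzaldehyde | COCOc1cc(C(CCl)Oc2c(C=O)c(OC)cc(OC)c2CC=C(C)C)ccc1OC | intermediate
10 | 4,6-dimethoxy-2-({1-[4-methoxy-3-(methoxymethoxy)phenyl]ethenyl}oxy)-3-(3-methylbut-2-en-1-yl)benzaldehyde | COCOc1cc(C(=C)Oc2c(C=O)c(OC)cc(OC)c2CC=C(C)C)ccc1OC | intermediate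
11 | (2S)-5,7-dimethoxy-2-[4-methoxy-3-(methoxymethoxy)phenyl]-8-(3-methylbut-2-en-1-yl)-2,3-dihydro-4H-chromen-4-one | COCOc1cc([C@@H]2CC(=O)c3c(OC)cc(OC)c(CC=C(C)C)c3O2)ccc1OC | intermediate
12 | (2S)-5-hydroxy-7-methoxy-2-[4-methoxy-3-(methoxymethoxy)phenyl]-8-(3-methylbut-2-en-1-yl)-2,3-dihydro-4H-chromen-4-one | COCOc1cc([C@@H]2CC(=O)c3c(O)cc(OC)c(CC=C(C)C)c3O2)ccc1OC | intermediate
13 | (2S)-5-hydroxy-2-(3-hydroxy-4-methoxyphenyl)-7-methoxy-8-(3-methylbut-2-en-1-yl)-2,3-dihydro-4H-chromen-4-one | COc1ccc([C@@H]2CC(=O)c3c(O)cc(OC)c(CC=C(C)C)c3O2)cc1O | target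

Total step count: 9. Longest linear sequence: 7 steps (steps 1, 2, 5, 6, 7, 8, 9 from compound 1; equally steps 3, 4, 5, 6, 7, 8, 9 from compound 6).

**Steps most likely to fail**

1. Step 7 (proposed new method). The acylrhodium hydride may decarbonylate before the alkene inserts, insertion may proceed in the exo sense, the cationic metal may hydrolyse the enol ether with trace water, or facial discrimination may be weak. The fallback uses known chemistry, sets out from 8 and 5 and comes back at 11. Racemic 8 is oxidised with Dess–Martin periodinane to 2-chloro-1-[4-methoxy-3-(methoxymethoxy)phenyl]ethan-1-one F1. Corey–Bakshi–Shibata reduction ((S)-2-methyl-CBS-oxazaborolidine, BH3·SMe2) should then give (S)-2-chloro-1-[4-methoxy-3-(methoxymethoxy)phenyl]ethan-1-ol F2. Mitsunobu etherification of 5 with F2 (PPh3, DIAD, toluene, 0 °C) should proceed with inversion to 2-{(1R)-2-chloro-1-[4-methoxy-3-(methoxymethoxy)phenyl]ethoxy}-4,6-dimethoxy-3-(3-methylbut-2-en-1-yl)benzaldehyde F3. Finkelstein exchange (NaI, acetone, reflux) gives 2-{(1R)-2-iodo-1-[4-methoxy-3-(methoxymethoxy)phenyl]ethoxy}-4,6-dimethoxy-3-(3-methylbut-2-en-1-yl)benzaldehyde F4. An N-heterocyclic carbene-catalysed intramolecular nucleophilic substitution (3-benzyl-5-(2-hydroxyethyl)-4-methylthiazolium chloride, DBU, 1,4-dioxane, 80 °C) then closes ring C: the Breslow intermediate of the aldehyde displaces iodide at C3 and forms the same C3–C4 bond without touching C2. This ring closure is a known route to chroman-4-ones; its price is reliance on clean inversion at an electron-rich benzylic carbinol.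

2. Step 5. The hindered, hydrogen-bonded phenoxide may capture the oxyphosphonium ion too slowly, so that the activated benzylic alcohol eliminates instead. The fallback sets out from 8 and 5 and comes back at 9. Alcohol 8 is converted (Cl3CCN, catalytic DBU, CH2Cl2, 0 °C) into racemic 2-chloro-1-[4-methoxy-3-(methoxymethoxy)phenyl]ethyl 2,2,2-trichloroacetimidate F5. Phenol 5 is then O-alkylated with F5 under acid catalysis (5 mol % TMSOTf, CH2Cl2, −40 °C) through the methoxy-stabilised benzylic cation, an SN1-type etherification in place of the redox condensation.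

3. Step 1. O-alkylation, C-alkylation at the position between the two methoxy groups, and double prenylation may compete with ortho C-prenylation. The fallback sets out from 1 and comes back at 3. Allylic etherification of 1 with methyl 2-methylbut-3-en-2-yl carbonate, catalysed by Pd(PPh3)4 (zerovalent palladium) in THF, should give the branched ether 1,3-dimethoxy-5-[(2-methylbut-3-en-2-yl)oxy]benzene F6. Aromatic Claisen rearrangement (N,N-diethylaniline, 180 °C) transposes it to the ortho-prenyl phenol 3, with the regiochemistry fixed by the [3,3] shift.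

**Further compounds**

F1 | step 7 | 2-chloro-1-[4-methoxy-3-(methoxymethoxy)phenyl]ethan-1-one | COCOc1cc(C(=O)CCl)ccc1OC
F2 | step 7 | (S)-2-chloro-1-[4-methoxy-3-(methoxymethoxy)phenyl]ethan-1-ol | COCOc1cc([C@H](O)CCl)ccc1OC
F3 | step 7 | 2-{(1R)-2-chloro-1-[4-methoxy-3-(methoxymethoxy)phenyl]ethoxy}-4,6-dimethoxy-3-(3-methylbut-2-en-1-yl)benzaldehyde | COCOc1cc([C@H](CCl)Oc2c(C=O)c(OC)cc(OC)c2CC=C(C)C)ccc1OC
F4 | step 7 | 2-{(1R)-2-iodo-1-[4-methoxy-3-(methoxymethoxy)phenyl]ethoxy}-4,6-dimethoxy-3-(3-methylbut-2-en-1-yl)benzaldehyde | COCOc1cc([C@H](CI)Oc2c(C=O)c(OC)cc(OC)c2CC=C(C)C)ccc1OC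
F5 | step 5 | racemic 2-chloro-1-[4-methoxy-3-(methoxymethoxy)phenyl]ethyl 2,2,2-trichloroacetimidate | COCOc1cc(C(CCl)OC(=N)C(Cl)(Cl)Cl)ccc1OC
F6 | step 1 | 1,3-dimethoxy-5-[(2-methylbut-3-en-2-yl)oxy]benzene | COc1cc(OC)cc(OC(C)(C)C=C)c1
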